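The flavonol is cut at the C4–C4a bond of ring C. An intramolecular Friedel–Crafts acylation of a (Z)-3-aryloxy-3-arylacrylic acid closes the pyranone ring and delivers the complete, fully protected flavone in one operation. The feature exploited is that C4a sits between the oxygenated carbons C8a and C5 of ring A and that O5 and O7 are mirror-related about the C6 methoxy group: a 3,5-bis(benzyloxy)-4-methoxyphenoxy unit therefore has two equivalent ortho carbons, so only one flavone can form. Afterwards the new C4 carbonyl singles out O5 by chelation. Ring B carries the (S)-side chain, built from the Roche ester.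

Key step: step 14

Remark: the conjugate adduct and the derived acid are drawn as Z isomers (anti addition); any E isomer is carried along, because the acidic key step interconverts the two geometries.

Step 1
Reactants: 1 methyl 3,5-dihydroxy-4-methoxybenzoate
Product: 2 methyl 3,5-bis(benzyloxy)-4-methoxybenzoate
Conditions: BnBr, K2CO3, DMF, 60 °C
Reagents that add atoms: benzyl bromide, BrCc1ccccc1
Why: Williamson ether synthesis, in which both phenoxides attack the benzylic carbon by SN2 while the methyl ester is inert to carbonate, so the symmetric dibenzyl ether should result.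

Step 2
Reactants: 2 methyl 3,5-bis(benzyloxy)-4-methoxybenzoate
Product: 3 [3,5-bis(benzyloxy)-4-methoxyphenyl]methanol
Conditions: LiAlH4, THF, 0 °C → rt
Reagents that add atoms: none
Why: Hydride reduction of an aryl ester to the benzylic alcohol, with aryl benzyl and methyl ethers inert to LiAlH4.

Step 3
Reactants: 3 [3,5-bis(benzyloxy)-4-methoxyphenyl]methanol
Product: 4 3,5-bis(benzyloxy)-4-methoxybenzaldehyde
Conditions: activated MnO2, CH2Cl2, rt
Reagents that add atoms: none
Why: Chemoselective MnO2 oxidation of a benzylic alcohol, which should stop at the aldehyde.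

Step 4
Reactants: 4 3,5-bis(benzyloxy)-4-methoxybenzaldehyde
Product: 6 3,5-bis(benzyloxy)-4-methoxyphenol, via aryl formate 5 (not isolated)
Conditions: mCPBA, CH2Cl2, rt; NaHCO3 wash; then K2CO3 (cat.), MeOH, rt
Reagents that add atoms: meta-chloroperoxybenzoic acid, OOC(=O)c1cccc(Cl)c1
Why: Baeyer–Villiger (Dakin-type) oxidation, in which the electron-rich trioxygenated aryl group migrates to oxygen in the peracid adduct and mild methanolysis cleaves the resulting aryl formate; a peracid is chosen because the aldehyde has no free ortho or para hydroxyl group for an alkaline Dakin reaction.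

Step 5
Reactants: 7 methyl (2R)-3-hydroxy-2-methylpropanoate ((R)-Roche ester)
Product: 8 methyl (2R)-3-(benzyloxy)-2-methylpropanoate
Conditions: BnOC(=NH)CCl3, TfOH (cat.), CH2Cl2/cyclohexane, 0 °C → rt
Reagents that add atoms: benzyl 2,2,2-trichloroacetimidate, N=C(OCc1ccccc1)C(Cl)(Cl)Cl
Why: Acid-catalysed O-benzylation with a trichloroacetimidate, which avoids base and so prevents β-elimination or epimerisation at the α-stereocenter, which takes no part in the reaction.

Step 6
Reactants: 8 methyl (2R)-3-(benzyloxy)-2-methylpropanoate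
Product: 9 (2R)-3-(benzyloxy)-2-methylpropanal
Conditions: DIBAL-H, CH2Cl2, −78 °C; MeOH, aq. potassium sodium tartrate; crude used at once
Reagents that add atoms: none
Why: Partial ester reduction with DIBAL-H, in which the tetrahedral aluminium hemiacetal, held by chelation to the β-benzyloxy oxygen, should survive at −78 °C until the quench, and immediate use protects the enolisable α-stereocenter.

Step 7
Reactants: 9 (2R)-3-(benzyloxy)-2-methylpropanal
Product: 10 benzyl (2S)-2-methylbut-3-en-1-yl ether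
Conditions: Ph3PCH3Br, KHMDS, THF, −78 → 0 °C
Reagents that add atoms: methyltriphenylphosphonium bromide, C[P+](c1ccccc1)(c1ccccc1)c1ccccc1.[Br-]
Why: Wittig methylenation, in which the unstabilised ylide should add to the aldehyde at low temperature faster than it enolises it, so the stereocenter is retained (the descriptor changes from R to S only because the CIP priorities change).

Step 8
Reactants: 11 2-iodophenol
Product: 12 1-(benzyloxy)-2-iodobenzene
Conditions: BnBr, K2CO3, acetone, reflux
Reagents that add atoms: benzyl bromide, BrCc1ccccc1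
Why: Williamson ether synthesis on the phenoxide, with the aryl iodide inert to these conditions.

Step 9
Reactants: 10 benzyl (2S)-2-methylbut-3-en-1-yl ether; 12 1-(benzyloxy)-2-iodobenzene
Product: 14 1-(benzyloxy)-2-[(3S)-4-(benzyloxy)-3-methylbutyl]benzene, via alkylborane 13 (not isolated)
Conditions: 10, 9-BBN, THF, 0 °C → rt; then 12, Pd(dppf)Cl2 (cat.), aq. K3PO4, DMF, 60 °C
Reagents that add atoms: none
Why: Anti-Markovnikov hydroboration of the terminal alkene followed by B-alkyl Suzuki–Miyaura coupling with the aryl iodide; the stereocenter is β to boron, takes part in neither event and should be carried through unchanged.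

Step 10
Reactants: 14 1-(benzyloxy)-2-[(3S)-4-(benzyloxy)-3-methylbutyl]benzene
Product: 15 1-(benzyloxy)-2-[(3S)-4-(benzyloxy)-3-methylbutyl]-4-iodobenzene
Conditions: NIS, CF3CO2H (cat.), MeCN, rt
Reagents that add atoms: N-iodosuccinimide, O=C1CCC(=O)N1I
Why: Electrophilic aromatic iodination, in which the benzyloxy group is the dominant director and its para carbon the least hindered activated site, while the unactivated benzyl phenyl rings should not react.

Step 11
Reactants: 15 1-(benzyloxy)-2-[(3S)-4-(benzyloxy)-3-methylbutyl]-4-iodobenzene; 16 methyl propiolate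
Product: 17 methyl 3-{4-(benzyloxy)-3-[(3S)-4-(benzyloxy)-3-methylbutyl]phenyl}prop-2-ynoate
Conditions: Pd(PPh3)2Cl2 (cat.), CuI (cat.), K2CO3, THF, 65 °C, excess 16 added slowly
Reagents that add atoms: none
Why: Sonogashira coupling of an aryl iodide with an alkynoate, run with carbonate instead of an amine base because amines add to propiolates in conjugate fashion.

Step 12
Reactants: 6 3,5-bis(benzyloxy)-4-methoxyphenol; 17 methyl 3-{4-(benzyloxy)-3-[(3S)-4-(benzyloxy)-3-methylbutyl]phenyl}prop-2-ynoate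
Product: 18 methyl (2Z)-3-[3,5-bis(benzyloxy)-4-methoxyphenoxy]-3-{4-(benzyloxy)-3-[(3S)-4-(benzyloxy)-3-methylbutyl]phenyl}prop-2-enoate
Conditions: K2CO3, DMF, 80 °C, under Ar
Reagents that add atoms: none
Why: Oxa-Michael (conjugate) addition of the phenoxide to the alkynoate, in which anti addition across the triple bond should place the aryloxy group cis to the ester, a geometry that is in any case not decisive for the later closure.

Step 13
Reactants: 18 methyl (2Z)-3-[3,5-bis(benzyloxy)-4-methoxyphenoxy]-3-{4-(benzyloxy)-3-[(3S)-4-(benzyloxy)-3-methylbutyl]phenyl}prop-2-enoate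
Product: 19 (2Z)-3-[3,5-bis(benzyloxy)-4-methoxyphenoxy]-3-{4-(benzyloxy)-3-[(3S)-4-(benzyloxy)-3-methylbutyl]phenyl}prop-2-enoic acid
Conditions: LiOH·H2O, THF/MeOH/H2O, 40 °C; then 1 M HCl to pH 3–4, 0 °C
Reagents that add atoms: lithium hydroxide, [Li+].[OH-]
Why: Saponification by acyl substitution at the ester carbon; the β-carbon of this vinylogous carbonate is deactivated toward hydroxide, and cold, mild acidification should avoid hydrolysis of the enol ether.

Step 14
Reactants: 19 (2Z)-3-[3,5-bis(benzyloxy)-4-methoxyphenoxy]-3-{4-(benzyloxy)-3-[(3S)-4-(benzyloxy)-3-methylbutyl]phenyl}prop-2-enoic acid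
Product: 21 5,7-bis(benzyloxy)-2-{4-(benzyloxy)-3-[(3S)-4-(benzyloxy)-3-methylbutyl]phenyl}-6-methoxy-4H-chromen-4-one, via mixed anhydride 20 (not isolated)
Conditions: (CF3CO)2O, CH2Cl2, 0 °C → rt; aq. NaHCO3 quench
Reagents that add atoms: none
Why: The acid is converted by (CF3CO)2O into mixed anhydride 20, whose acyl carbon (ionised or not) is attacked by the ring A carbon ortho to the ether oxygen, and loss of a proton together with CF3CO2H restores aromaticity to give the chromen-4-one. The closest known reaction type is the classical intramolecular Friedel–Crafts acylation of β-aryloxycinnamic acids to flavones. Ring C closes as a six-membered ring by electrophilic aromatic substitution, the acyl carbon (C4) bonding to the arene carbon (C4a) so that the aromatic bond C4a–C8a becomes part of the new ring. No stereocenter is created, and the remote (S)-centre of the side chain has no ionisable neighbour and should be untouched. Regioselectivity is secured by the substrate, since the two carbons ortho to the ether oxygen are related by the mirror plane through that oxygen and the 4-methoxy group, and each is activated ortho/para by three oxygens. Closure onto ring B (indenone formation) is not expected, because its ortho carbons are meta to the benzyloxy group and would need a five-membered ring from the E acid, while acid-mediated C-protonation of the push–pull alkene lets E and Z acids interconvert and drain through the Z form.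

Step 15
Reactants: 21 5,7-bis(benzyloxy)-2-{4-(benzyloxy)-3-[(3S)-4-(benzyloxy)-3-methylbutyl]phenyl}-6-methoxy-4H-chromen-4-one
Product: 22 7-(benzyloxy)-2-{4-(benzyloxy)-3-[(3S)-4-(benzyloxy)-3-methylbutyl]phenyl}-5-hydroxy-6-methoxy-4H-chromen-4-one
Conditions: MgBr2·OEt2, toluene/Et2O, 80 °C; then 1 M HCl
Reagents that add atoms: none
Why: Chelation-directed Lewis acid cleavage of an ether, in which magnesium bridges the C4 carbonyl and O5 so that bromide attacks only the benzylic carbon on O5 by SN2, while the benzyl ethers at O7, O4' and on the side chain cannot form such a chelate and should remain.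

Step 16
Reactants: 22 7-(benzyloxy)-2-{4-(benzyloxy)-3-[(3S)-4-(benzyloxy)-3-methylbutyl]phenyl}-5-hydroxy-6-methoxy-4H-chromen-4-one
Product: 23 7-(benzyloxy)-2-{4-(benzyloxy)-3-[(3S)-4-(benzyloxy)-3-methylbutyl]phenyl}-5,6-dimethoxy-4H-chromen-4-one
Conditions: MeI, K2CO3, DMF, 50 °C
Reagents that add atoms: iodomethane, CI
Why: Williamson O-methylation, in which warming with excess MeI should overcome the hydrogen bond of the 5-hydroxyl to the C4 carbonyl, no other acidic site being present.

Step 17
Reactants: 23 7-(benzyloxy)-2-{4-(benzyloxy)-3-[(3S)-4-(benzyloxy)-3-methylbutyl]phenyl}-5,6-dimethoxy-4H-chromen-4-one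
Product: 25 7-(benzyloxy)-2-{4-(benzyloxy)-3-[(3S)-4-(benzyloxy)-3-methylbutyl]phenyl}-3-hydroxy-5,6-dimethoxy-4H-chromen-4-one, via epoxide 24 (not isolated)
Conditions: DMDO in acetone, CH2Cl2, 0 °C → rt; then p-TsOH (cat.), CH2Cl2, rt
Reagents that add atoms: dimethyldioxirane, CC1(C)OO1
Why: Epoxidation of the flavone C2=C3 bond by the neutral dioxirane, followed by acid-catalysed opening at C2 (cation stabilised by O1 and ring B) and loss of H3, the known conversion of 5-O-alkylated flavones into flavonols, in which the two epoxide stereocenters disappear.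

Step 18
Reactants: 25 7-(benzyloxy)-2-{4-(benzyloxy)-3-[(3S)-4-(benzyloxy)-3-methylbutyl]phenyl}-3-hydroxy-5,6-dimethoxy-4H-chromen-4-one
Product: 26 3,7-dihydroxy-2-{4-hydroxy-3-[(3S)-4-hydroxy-3-methylbutyl]phenyl}-5,6-dimethoxy-4H-chromen-4-one (CNP0253239.1)
Conditions: H2 (1 atm), 10% Pd/C, EtOAc/MeOH, rt
Reagents that add atoms: none
Why: Catalytic hydrogenolysis of the two aryl benzyl ethers and the alkyl benzyl ether; the chromen-4-one core of a flavonol should not be reduced under these mild conditions, and the (S)-stereocenter carries no benzylic or allylic C–O bond.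

Compound list

1 | methyl 3,5-dihydroxy-4-methoxybenzoate | COC(=O)c1cc(O)c(OC)c(O)c1 | starting material
2 | methyl 3,5-bis(benzyloxy)-4-methoxybenzoate | COC(=O)c1cc(OCc2ccccc2)c(OC)c(OCc2ccccc2)c1 | intermediate
3 | [3,5-bis(benzyloxy)-4-methoxyphenyl]methanol | OCc1cc(OCc2ccccc2)c(OC)c(OCc2ccccc2)c1 | intermediate
4 | 3,5-bis(benzyloxy)-4-methoxybenzaldehyde | O=Cc1cc(OCc2ccccc2)c(OC)c(OCc2ccccc2)c1 | intermediate
5 | 3,5-bis(benzyloxy)-4-methoxyphenyl formate (formed in the flask, not isolated) | O=COc1cc(OCc2ccccc2)c(OC)c(OCc2ccccc2)c1 | intermediate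
6 | 3,5-bis(benzyloxy)-4-methoxyphenol | Oc1cc(OCc2ccccc2)c(OC)c(OCc2ccccc2)c1 | intermediate
7 | methyl (2R)-3-hydroxy-2-methylpropanoate ((R)-Roche ester) | COC(=O)[C@H](C)CO | starting material
8 | methyl (2R)-3-(benzyloxy)-2-methylpropanoate | COC(=O)[C@H](C)COCc1ccccc1 | intermediate
9 | (2R)-3-(benzyloxy)-2-methylpropanal | O=C[C@H](C)COCc1ccccc1 | intermediate
10 | benzyl (2S)-2-methylbut-3-en-1-yl ether | C=C[C@H](C)COCc1ccccc1 | intermediate
11 | 2-iodophenol | Oc1ccccc1I | starting material
12 | 1-(benzyloxy)-2-iodobenzene | Ic1ccccc1OCc1ccccc1 | intermediate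
13 | 9-[(3S)-4-(benzyloxy)-3-methylbutyl]-9-borabicyclo[3.3.1]nonane (formed in the flask, not isolated) | B1(CC[C@H](C)COCc2ccccc2)C2CCCC1CCC2 | intermediate
14 | 1-(benzyloxy)-2-[(3S)-4-(benzyloxy)-3-methylbutyl]benzene | c1ccc(OCc2ccccc2)c(CC[C@H](C)COCc2ccccc2)c1 | intermediate
15 | 1-(benzyloxy)-2-[(3S)-4-(benzyloxy)-3-methylbutyl]-4-iodobenzene | Ic1ccc(OCc2ccccc2)c(CC[C@H](C)COCc2ccccc2)c1 | intermediate
16 | methyl propiolate | C#CC(=O)OC | starting material
17 | methyl 3-{4-(benzyloxy)-3-[(3S)-4-(benzyloxy)-3-methylbutyl]phenyl}prop-2-ynoate | COC(=O)C#Cc1ccc(OCc2ccccc2)c(CC[C@H](C)COCc2ccccc2)c1 | intermediate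
18 | methyl (2Z)-3-[3,5-bis(benzyloxy)-4-methoxyphenoxy]-3-{4-(benzyloxy)-3-[(3S)-4-(benzyloxy)-3-methylbutyl]phenyl}prop-2-enoate | COC(=O)/C=C(\Oc1cc(OCc2ccccc2)c(OC)c(OCc2ccccc2)c1)c1ccc(OCc2ccccc2)c(CC[C@H](C)COCc2ccccc2)c1 | intermediate
19 | (2Z)-3-[3,5-bis(benzyloxy)-4-methoxyphenoxy]-3-{4-(benzyloxy)-3-[(3S)-4-(benzyloxy)-3-methylbutyl]phenyl}prop-2-enoic acid | OC(=O)/C=C(\Oc1cc(OCc2ccccc2)c(OC)c(OCc2ccccc2)c1)c1ccc(OCc2ccccc2)c(CC[C@H](C)COCc2ccccc2)c1 | intermediate
20 | mixed anhydride of acid 19 and trifluoroacetic acid (formed in the flask, not isolated) | FC(F)(F)C(=O)OC(=O)/C=C(\Oc1cc(OCc2ccccc2)c(OC)c(OCc2ccccc2)c1)c1ccc(OCc2ccccc2)c(CC[C@H](C)COCc2ccccc2)c1 | intermediate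
21 | 5,7-bis(benzyloxy)-2-{4-(benzyloxy)-3-[(3S)-4-(benzyloxy)-3-methylbutyl]phenyl}-6-methoxy-4H-chromen-4-one | COc1c(OCc2ccccc2)cc2oc(-c3ccc(OCc4ccccc4)c(CC[C@H](C)COCc4ccccc4)c3)cc(=O)c2c1OCc1ccccc1 | intermediate
22 | 7-(benzyloxy)-2-{4-(benzyloxy)-3-[(3S)-4-(benzyloxy)-3-methylbutyl]phenyl}-5-hydroxy-6-methoxy-4H-chromen-4-one | COc1c(OCc2ccccc2)cc2oc(-c3ccc(OCc4ccccc4)c(CC[C@H](C)COCc4ccccc4)c3)cc(=O)c2c1O | intermediate
23 | 7-(benzyloxy)-2-{4-(benzyloxy)-3-[(3S)-4-(benzyloxy)-3-methylbutyl]phenyl}-5,6-dimethoxy-4H-chromen-4-one | COc1c(OCc2ccccc2)cc2oc(-c3ccc(OCc4ccccc4)c(CC[C@H](C)COCc4ccccc4)c3)cc(=O)c2c1OC | intermediate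
24 | 2,3-epoxide of 23 (2,3-epoxy-2,3-dihydroflavone, both epoxide diastereomers; formed in the flask, not isolated) | COc1c(OCc2ccccc2)cc2OC3(c4ccc(OCc5ccccc5)c(CC[C@H](C)COCc5ccccc5)c4)OC3C(=O)c2c1OC | intermediate
25 | 7-(benzyloxy)-2-{4-(benzyloxy)-3-[(3S)-4-(benzyloxy)-3-methylbutyl]phenyl}-3-hydroxy-5,6-dimethoxy-4H-chromen-4-one | COc1c(OCc2ccccc2)cc2oc(-c3ccc(OCc4ccccc4)c(CC[C@H](C)COCc4ccccc4)c3)c(O)c(=O)c2c1OC | intermediate
26 | 3,7-dihydroxy-2-{4-hydroxy-3-[(3S)-4-hydroxy-3-methylbutyl]phenyl}-5,6-dimethoxy-4H-chromen-4-one (CNP0253239.1) | COc1c(O)cc2oc(-c3ccc(O)c(CC[C@H](C)CO)c3)c(O)c(=O)c2c1OC | target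

Total step count: 18.
Longest linear sequence: 13 steps (steps 5, 6, 7, 9, 10, 11, 12, 13, 14, 15, 16, 17, 18; from 7 to 26).

Steps most likely to fail

1. Step 14 (ring C closure). The trifluoroacetic acid released may strip or shift the ring A benzyl groups, the aryl enol ether may be cleaved, or ring A may be C-trifluoroacetylated before the acyl carbon reaches C4a. The fallback builds ring C without acid by a carbonylative annulation; it sets out from phenol 6 and aryl iodide 15 and comes back to the route at flavone 21. Phenol 6 should be mono-iodinated with NIS in CH2Cl2 at 0 °C at one of its two equivalent ortho carbons to give 3,5-bis(benzyloxy)-2-iodo-4-methoxyphenol F1. Iodide 15 should couple with trimethylsilylacetylene (Pd(PPh3)2Cl2, CuI, Et3N, rt) to give ({4-(benzyloxy)-3-[(3S)-4-(benzyloxy)-3-methylbutyl]phenyl}ethynyl)trimethylsilane F2, from which K2CO3 in MeOH should release 1-(benzyloxy)-2-[(3S)-4-(benzyloxy)-3-methylbutyl]-4-ethynylbenzene F3. F1 and F3 are then combined under CO (1 atm) with Pd(PPh3)2Cl2 in Et2NH/DMF at 120 °C in a sealed vessel. Carbonylative Sonogashira coupling should give 1-[2,4-bis(benzyloxy)-6-hydroxy-3-methoxyphenyl]-3-{4-(benzyloxy)-3-[(3S)-4-(benzyloxy)-3-methylbutyl]phenyl}prop-2-yn-1-one F4, which should close in the same flask by 6-endo attack of the phenol oxygen on the ynone to give 21.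

2. Step 17 (C3 hydroxylation). Oxygen transfer to the electron-poor C2=C3 bond is slow, so oxidation of the benzylic C–H bonds of the three benzyl ethers, or of the tertiary C–H of the side chain, may compete. The fallback replaces electrophilic oxidation by C3 metalation; it sets out from 23 and comes back at 25. Deprotonation of 23 at C3 with LDA in THF at −78 °C should give [7-(benzyloxy)-2-{4-(benzyloxy)-3-[(3S)-4-(benzyloxy)-3-methylbutyl]phenyl}-5,6-dimethoxy-4-oxo-4H-chromen-3-yl]lithium F5. Trapping with B(OMe)3 should give dimethyl [7-(benzyloxy)-2-{4-(benzyloxy)-3-[(3S)-4-(benzyloxy)-3-methylbutyl]phenyl}-5,6-dimethoxy-4-oxo-4H-chromen-3-yl]boronate F6, which H2O2 in AcOH should oxidise at the C–B bond to flavonol 25.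

3. Step 12 (union of the two aryl units). Addition of the phenoxide to a donor-substituted alkynoate may be sluggish or reversible, and the electron-rich phenoxide may be air-oxidised on long heating. The fallback turns the addition into a substitution at a vinyl iodide; it sets out from 17 and comes back at 18. Hydroiodination of 17 with NaI in AcOH at 80 °C (anti addition) should give methyl (2Z)-3-{4-(benzyloxy)-3-[(3S)-4-(benzyloxy)-3-methylbutyl]phenyl}-3-iodoprop-2-enoate F7. An Ullmann-type vinylic C–O coupling of F7 with phenol 6 (CuI, N,N-dimethylglycine, Cs2CO3, dioxane, 90 °C) should then give 18 with retention of the double-bond geometry.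

Further compounds

F1 | step 14 | 3,5-bis(benzyloxy)-2-iodo-4-methoxyphenol | Oc1cc(OCc2ccccc2)c(OC)c(OCc2ccccc2)c1I
F2 | step 14 | ({4-(benzyloxy)-3-[(3S)-4-(benzyloxy)-3-methylbutyl]phenyl}ethynyl)trimethylsilane | C[Si](C)(C)C#Cc1ccc(OCc2ccccc2)c(CC[C@H](C)COCc2ccccc2)c1
F3 | step 14 | 1-(benzyloxy)-2-[(3S)-4-(benzyloxy)-3-methylbutyl]-4-ethynylbenzene | C#Cc1ccc(OCc2ccccc2)c(CC[C@H](C)COCc2ccccc2)c1
F4 | step 14 | 1-[2,4-bis(benzyloxy)-6-hydroxy-3-methoxyphenyl]-3-{4-(benzyloxy)-3-[(3S)-4-(benzyloxy)-3-methylbutyl]phenyl}prop-2-yn-1-one | O=C(C#Cc1ccc(OCc2ccccc2)c(CC[C@H](C)COCc2ccccc2)c1)c1c(O)cc(OCc2ccccc2)c(OC)c1OCc1ccccc1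
F5 | step 17 | [7-(benzyloxy)-2-{4-(benzyloxy)-3-[(3S)-4-(benzyloxy)-3-methylbutyl]phenyl}-5,6-dimethoxy-4-oxo-4H-chromen-3-yl]lithium | [Li]c1c(-c2ccc(OCc3ccccc3)c(CC[C@H](C)COCc3ccccc3)c2)oc2cc(OCc3ccccc3)c(OC)c(OC)c2c1=O
F6 | step 17 | dimethyl [7-(benzyloxy)-2-{4-(benzyloxy)-3-[(3S)-4-(benzyloxy)-3-methylbutyl]phenyl}-5,6-dimethoxy-4-oxo-4H-chromen-3-yl]boronate | COB(OC)c1c(-c2ccc(OCc3ccccc3)c(CC[C@H](C)COCc3ccccc3)c2)oc2cc(OCc3ccccc3)c(OC)c(OC)c2c1=O
F7 | step 12 | methyl (2Z)-3-{4-(benzyloxy)-3-[(3S)-4-(benzyloxy)-3-methylbutyl]phenyl}-3-iodoprop-2-enoate | COC(=O)/C=C(\I)c1ccc(OCc2ccccc2)c(CC[C@H](C)COCc2ccccc2)c1
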